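The plan cuts the C1–C2 bond of the quinone ring, between the C1 carbonyl carbon and C2, the ring carbon that carries the side chain. A Moore rearrangement closes that bond. A 2-alkenyl-2-hydroxybenzocyclobutenone opens thermally to an o-quinoid vinylketene, 6π electrocyclisation joins the ketene carbon to the alkene terminus, and oxidation in the same flask gives the naphthoquinone. One operation thus builds the whole quinone ring with the preformed (R)-carbinol attached. It exploits the 1,4-dioxygenation of this ring (O at C1 from the ketene, O at C4 from the carbinol). It also exploits the symmetric 5,8-dioxygenated benzo ring, which makes both carbonyls of the benzocyclobutenedione precursor equivalent.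

Key step: step 11

Assumption: the naphthazarin core equilibrates rapidly between its tautomers and is written with the side chain on the quinone ring; the carbinol centre created in step 10 is carried as a mixture of epimers because step 11 destroys it.

Step 1
Reactants: 1 2-bromo-1,4-dimethoxybenzene; 2 1,1-diethoxyethene
Product: 5 2,5-dimethoxybicyclo[4.2.0]octa-1,3,5-trien-7-one (3,6-dimethoxybenzocyclobutenone), via 3,6-dimethoxybenzyne 3 (not isolated), via diethyl ketal 4 (not isolated)
Conditions: NaNH2, THF, reflux; then 1 M aq. HCl, THF, rt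
Reagents that add atoms: water (O)
Why: NaNH2 removes HBr to give the symmetric aryne 3, which undergoes the known aryne–ketene acetal [2+2] cycloaddition to the only possible regioisomer, and mild acid hydrolysis of ketal 4 releases the strained ketone.

Step 2
Reactants: 5 2,5-dimethoxybicyclo[4.2.0]octa-1,3,5-trien-7-one
Product: 6 8,8-dibromo-2,5-dimethoxybicyclo[4.2.0]octa-1,3,5-trien-7-one
Conditions: NBS (2.2 equiv), dibenzoyl peroxide (cat.), PhCF3, reflux, hν
Reagents that add atoms: N-bromosuccinimide (O=C1CCC(=O)N1Br)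
Why: Wohl–Ziegler radical bromination should take both hydrogens of the only benzylic, carbonyl-flanked CH2 group, with the non-polar medium and the acyl substituent holding back ionic bromination of the ring.

Step 3
Reactants: 6 8,8-dibromo-2,5-dimethoxybicyclo[4.2.0]octa-1,3,5-trien-7-one
Product: 7 2,5-dimethoxybicyclo[4.2.0]octa-1,3,5-triene-7,8-dione (3,6-dimethoxybenzocyclobutenedione)
Conditions: 50% aq. H2SO4, 60 °C
Reagents that add atoms: water (O)
Why: Acid hydrolysis of a geminal dihalide gives the second carbonyl, and the aryl methyl ethers and the non-enolisable 1,2-dione tolerate aqueous acid.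

Step 4
Reactants: 7 2,5-dimethoxybicyclo[4.2.0]octa-1,3,5-triene-7,8-dione
Product: 8 2,5-dihydroxybicyclo[4.2.0]octa-1,3,5-triene-7,8-dione
Conditions: BBr3, CH2Cl2, −78 °C to rt; then H2O
Reagents that add atoms: none
Why: Lewis-acid ether cleavage with BBr3 is helped by chelation of boron between each methoxy oxygen and the neighbouring carbonyl, and it is placed here because the robust dione tolerates what the finished side chain would not.

Step 5
Reactants: 8 2,5-dihydroxybicyclo[4.2.0]octa-1,3,5-triene-7,8-dione
Product: 9 2,5-bis(tert-butyldimethylsilyloxy)bicyclo[4.2.0]octa-1,3,5-triene-7,8-dione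
Conditions: TBSOTf, 2,6-lutidine, CH2Cl2, 0 °C
Reagents that add atoms: tert-butyldimethylsilyl trifluoromethanesulfonate (CC(C)(C)[Si](C)(C)OS(=O)(=O)C(F)(F)F)
Why: Silylation of both phenols with a silyl triflate and a hindered, non-nucleophilic base avoids amine attack on the strained dione and installs groups that fluoride removes at the end.

Step 6
Reactants: 10 4-methylpent-3-enoic acid
Product: 12 N-methoxy-N,4-dimethylpent-3-enamide, via acyl imidazolide 11 (not isolated)
Conditions: 1,1'-carbonyldiimidazole, CH2Cl2, rt; then MeNHOMe·HCl, rt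
Reagents that add atoms: N,O-dimethylhydroxylamine hydrochloride (CNOC.Cl)
Why: Acyl imidazolide activation followed by aminolysis (Weinreb amide formation) runs under near-neutral conditions that should leave the β,γ-double bond in place.

Step 7
Reactants: 12 N-methoxy-N,4-dimethylpent-3-enamide; 13 (E)-1,2-bis(tributylstannyl)ethene
Product: 15 (E)-6-methyl-1-(tributylstannyl)hepta-1,5-dien-3-one, via (E)-2-(tributylstannyl)vinyllithium 14 (not isolated)
Conditions: 13, n-BuLi (1 equiv), THF, −78 °C; then 12, −78 °C; AcOH quench at −78 °C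
Reagents that add atoms: none
Why: Tin–lithium exchange at one terminus of 13 gives the (E)-vinyllithium 14 with retention, the Weinreb ketone synthesis stops at the ketone, and the cold acetic acid quench guards against migration of the skipped double bond into conjugation.

Step 8
Reactants: 15 (E)-6-methyl-1-(tributylstannyl)hepta-1,5-dien-3-one
Product: 16 (1E,3R)-6-methyl-1-(tributylstannyl)hepta-1,5-dien-3-ol
Conditions: (S)-1-methyl-3,3-diphenyltetrahydro-1H,3H-pyrrolo[1,2-c][1,3,2]oxazaborole (15 mol %), catecholborane, toluene, −78 °C; then aq. NaHCO3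
Reagents that add atoms: none
Why: In this Corey–Bakshi–Shibata reduction the ketone binds to the (S)-catalyst with the larger stannylvinyl arm turned away from the B-methyl group, so hydride reaches the Si face and sets the (R)-carbinol, the only stereocentre of the target, while catecholborane at low temperature leaves both C=C bonds alone.

Step 9
Reactants: 16 (1E,3R)-6-methyl-1-(tributylstannyl)hepta-1,5-dien-3-ol
Product: 17 (1E,3R)-3-(tert-butyldimethylsilyloxy)-6-methyl-1-(tributylstannyl)hepta-1,5-diene
Conditions: TBSCl, imidazole, DMF, rt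
Reagents that add atoms: tert-butyldimethylsilyl chloride (CC(C)(C)[Si](C)(C)Cl)
Why: Standard silyl ether formation under mildly basic conditions protects the alcohol for the organolithium step without protodestannylation and without touching the stereocentre.

Step 10
Reactants: 17 (1E,3R)-3-(tert-butyldimethylsilyloxy)-6-methyl-1-(tributylstannyl)hepta-1,5-diene; 9 2,5-bis(tert-butyldimethylsilyloxy)bicyclo[4.2.0]octa-1,3,5-triene-7,8-dione
Product: 19 8-hydroxy-8-[(1E,3R)-3-(tert-butyldimethylsilyloxy)-6-methylhepta-1,5-dien-1-yl]-2,5-bis(tert-butyldimethylsilyloxy)bicyclo[4.2.0]octa-1,3,5-trien-7-one (both C8 epimers), via side-chain vinyllithium 18 (not isolated)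
Conditions: 17, n-BuLi, THF, −78 °C; cannulated into 9, THF, −78 °C; AcOH quench at −78 °C
Reagents that add atoms: none
Why: Tin–lithium exchange keeps the (E)-geometry and 1,2-addition of one equivalent of 18 to either of the two equivalent carbonyls of 9 gives the carbinol, whose new centre forms without control and needs none because step 11 flattens it.

Step 11
Reactants: 19 8-hydroxy-8-[(1E,3R)-3-(tert-butyldimethylsilyloxy)-6-methylhepta-1,5-dien-1-yl]-2,5-bis(tert-butyldimethylsilyloxy)bicyclo[4.2.0]octa-1,3,5-trien-7-one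
Product: 23 2-[(1R)-1-(tert-butyldimethylsilyloxy)-4-methylpent-3-en-1-yl]-5,8-bis(tert-butyldimethylsilyloxy)naphthalene-1,4-dione, via o-quinoid vinylketene 20 (not isolated), via keto tautomer 21 (not isolated), via naphthalene-1,4-diol 22 (not isolated)
Conditions: degassed p-xylene (0.01 M), 138 °C; cool to rt, then Ag2O
Reagents that add atoms: none
Why: Heating opens the strained C7–C8 bond of the four-membered ring in a conrotatory 4π electrocyclic reaction to the o-quinoid vinylketene 20, whose ketene carbon (future C1) bonds to the distal alkene carbon (future C2) in a disrotatory 6π electrocyclisation that restores the benzo ring; enolisation of 21 gives naphthalenediol 22 and Ag2O dehydrogenates it to quinone 23. The closest known reaction type is the Moore rearrangement of 4-alkenyl-4-hydroxycyclobutenones and of their benzo-fused analogues to hydroquinones and quinones. The single ring closed is the six-membered quinone ring, by 6π electrocyclic closure of the triene made up of the ketene C=C, the exocyclic enol C=C and the side-chain C=C, driven by release of four-ring strain and by rearomatisation. The only new stereocentre, C2 of 21, is transient and vanishes on enolisation, while the (R)-silyloxy centre next to it takes part in no bond change and is carried through intact. The step needs the alkenyl group to rotate inward toward the ketene, which the donor hydroxyl on the same carbon secures through its strong preference for outward rotation (torquoselectivity), and this also holds the enol OH away from the ketene so that lactonisation is disfavoured. The closed-shell alkenyl precursor is preferred to an alkynyl one because the latter would pass through a σ-radical at C3 placed for 5-exo addition to the prenyl double bond.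

Step 12
Reactants: 23 2-[(1R)-1-(tert-butyldimethylsilyloxy)-4-methylpent-3-en-1-yl]-5,8-bis(tert-butyldimethylsilyloxy)naphthalene-1,4-dione
Product: 24 5,8-dihydroxy-2-[(1R)-1-hydroxy-4-methylpent-3-en-1-yl]naphthalene-1,4-dione
Conditions: HF·pyridine, pyridine, THF, 0 °C to rt
Reagents that add atoms: none
Why: Buffered fluoride-mediated desilylation cleaves the two aryl silyl ethers and the secondary silyl ether at Si–O and not at C–O, so the (R)-centre is retained and the naphthazarin core appears under non-basic conditions.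

Step 13
Reactants: 25 2-bromo-3-methylbut-2-ene; 26 oxirane
Product: 28 3,4-dimethylpent-3-en-1-ol, via 3-methylbut-2-en-2-yllithium 27 (not isolated)
Conditions: t-BuLi (2 equiv), Et2O, −78 °C; then oxirane, −78 °C to rt; H2O
Reagents that add atoms: none
Why: Bromine–lithium exchange gives the tetrasubstituted vinyllithium 27, which has no geometry to lose, and SN2 opening of unhindered oxirane by the organolithium adds the two-carbon alcohol arm.

Step 14
Reactants: 28 3,4-dimethylpent-3-en-1-ol
Product: 30 3,4-dimethylpent-3-enoic acid, via 3,4-dimethylpent-3-enal 29 (not isolated)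
Conditions: 2,2,6,6-tetramethylpiperidin-1-oxyl (cat.), PhI(OAc)2 (2.2 equiv), MeCN–H2O, rt
Reagents that add atoms: water (O)
Why: Oxoammonium-catalysed oxidation in aqueous MeCN takes the primary alcohol through aldehyde 29 and its hydrate to the acid under near-neutral conditions, which should keep the tetrasubstituted β,γ-double bond from moving into conjugation or lactonising.

Step 15
Reactants: 24 5,8-dihydroxy-2-[(1R)-1-hydroxy-4-methylpent-3-en-1-yl]naphthalene-1,4-dione; 30 3,4-dimethylpent-3-enoic acid
Product: 32 (1R)-1-(5,8-dihydroxy-1,4-dioxo-1,4-dihydronaphthalen-2-yl)-4-methylpent-3-en-1-yl 3,4-dimethylpent-3-enoate (target), via O-acylisourea 31 (not isolated)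
Conditions: DCC, 4-(dimethylamino)pyridine (cat.), CH2Cl2, 0 °C to rt
Reagents that add atoms: none
Why: Steglich esterification should acylate only the side-chain secondary alcohol because the two peri-hydroxyls are tied up in strong hydrogen bonds to the quinone carbonyls, and the C–O bond of the stereocentre is not broken, so (R) is retained.

Compound list
1 | 2-bromo-1,4-dimethoxybenzene | COc1ccc(OC)c(Br)c1 | starting material
2 | 1,1-diethoxyethene | C=C(OCC)OCC | starting material
3 | 3,6-dimethoxybenzyne | COC1=CC=C(OC)C#C1 | intermediate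
4 | 7,7-diethoxy-2,5-dimethoxybicyclo[4.2.0]octa-1,3,5-triene | CCOC1(OCC)Cc2c(OC)ccc(OC)c21 | intermediate
5 | 2,5-dimethoxybicyclo[4.2.0]octa-1,3,5-trien-7-one | COc1ccc(OC)c2c1CC2=O | intermediate
6 | 8,8-dibromo-2,5-dimethoxybicyclo[4.2.0]octa-1,3,5-trien-7-one | COc1ccc(OC)c2c1C(Br)(Br)C2=O | intermediate
7 | 2,5-dimethoxybicyclo[4.2.0]octa-1,3,5-triene-7,8-dione | COc1ccc(OC)c2c1C(=O)C2=O | intermediate
8 | 2,5-dihydroxybicyclo[4.2.0]octa-1,3,5-triene-7,8-dione | Oc1ccc(O)c2c1C(=O)C2=O | intermediate
9 | 2,5-bis(tert-butyldimethylsilyloxy)bicyclo[4.2.0]octa-1,3,5-triene-7,8-dione | CC(C)(C)[Si](C)(C)Oc1ccc(O[Si](C)(C)C(C)(C)C)c2c1C(=O)C2=O | intermediate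
10 | 4-methylpent-3-enoic acid | CC(C)=CCC(=O)O | starting material
11 | 1-(imidazol-1-yl)-4-methylpent-3-en-1-one | CC(C)=CCC(=O)n1ccnc1 | intermediate
12 | N-methoxy-N,4-dimethylpent-3-enamide | CC(C)=CCC(=O)N(C)OC | intermediate
13 | (E)-1,2-bis(tributylstannyl)ethene | CCCC[Sn](CCCC)(CCCC)/C=C/[Sn](CCCC)(CCCC)CCCC | starting material
14 | (E)-2-(tributylstannyl)vinyllithium | [Li]/C=C/[Sn](CCCC)(CCCC)CCCC | intermediate
15 | (E)-6-methyl-1-(tributylstannyl)hepta-1,5-dien-3-one | CC(C)=CCC(=O)/C=C/[Sn](CCCC)(CCCC)CCCC | intermediate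
16 | (1E,3R)-6-methyl-1-(tributylstannyl)hepta-1,5-dien-3-ol | CC(C)=CC[C@@H](O)/C=C/[Sn](CCCC)(CCCC)CCCC | intermediate
17 | (1E,3R)-3-(tert-butyldimethylsilyloxy)-6-methyl-1-(tributylstannyl)hepta-1,5-diene | CC(C)=CC[C@@H](O[Si](C)(C)C(C)(C)C)/C=C/[Sn](CCCC)(CCCC)CCCC | intermediate
18 | (1E,3R)-3-(tert-butyldimethylsilyloxy)-6-methylhepta-1,5-dien-1-yllithium | CC(C)=CC[C@@H](O[Si](C)(C)C(C)(C)C)/C=C/[Li] | intermediate
19 | 8-hydroxy-8-[(1E,3R)-3-(tert-butyldimethylsilyloxy)-6-methylhepta-1,5-dien-1-yl]-2,5-bis(tert-butyldimethylsilyloxy)bicyclo[4.2.0]octa-1,3,5-trien-7-one, C8 epimers | CC(C)=CC[C@@H](O[Si](C)(C)C(C)(C)C)/C=C/C1(O)C(=O)c2c(O[Si](C)(C)C(C)(C)C)ccc(O[Si](C)(C)C(C)(C)C)c21 | intermediate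
20 | o-quinoid vinylketene from ring opening of 19 | CC(C)=CC[C@@H](O[Si](C)(C)C(C)(C)C)/C=C/C(O)=C1C(O[Si](C)(C)C(C)(C)C)=CC=C(O[Si](C)(C)C(C)(C)C)C1=C=O | intermediate
21 | 4-hydroxy-2-[(1R)-1-(tert-butyldimethylsilyloxy)-4-methylpent-3-en-1-yl]-5,8-bis(tert-butyldimethylsilyloxy)naphthalen-1(2H)-one | CC(C)=CC[C@@H](O[Si](C)(C)C(C)(C)C)C1C=C(O)c2c(O[Si](C)(C)C(C)(C)C)ccc(O[Si](C)(C)C(C)(C)C)c2C1=O | intermediate
22 | 2-[(1R)-1-(tert-butyldimethylsilyloxy)-4-methylpent-3-en-1-yl]-5,8-bis(tert-butyldimethylsilyloxy)naphthalene-1,4-diol | CC(C)=CC[C@@H](O[Si](C)(C)C(C)(C)C)c1cc(O)c2c(O[Si](C)(C)C(C)(C)C)ccc(O[Si](C)(C)C(C)(C)C)c2c1O | intermediate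
23 | 2-[(1R)-1-(tert-butyldimethylsilyloxy)-4-methylpent-3-en-1-yl]-5,8-bis(tert-butyldimethylsilyloxy)naphthalene-1,4-dione | CC(C)=CC[C@@H](O[Si](C)(C)C(C)(C)C)C1=CC(=O)c2c(O[Si](C)(C)C(C)(C)C)ccc(O[Si](C)(C)C(C)(C)C)c2C1=O | intermediate
24 | 5,8-dihydroxy-2-[(1R)-1-hydroxy-4-methylpent-3-en-1-yl]naphthalene-1,4-dione | CC(C)=CC[C@@H](O)C1=CC(=O)c2c(O)ccc(O)c2C1=O | intermediate
25 | 2-bromo-3-methylbut-2-ene | CC(C)=C(C)Br | starting material
26 | oxirane | C1CO1 | starting material
27 | 3-methylbut-2-en-2-yllithium | CC(C)=C(C)[Li] | intermediate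
28 | 3,4-dimethylpent-3-en-1-ol | CC(C)=C(C)CCO | intermediate
29 | 3,4-dimethylpent-3-enal | CC(C)=C(C)CC=O | intermediate
30 | 3,4-dimethylpent-3-enoic acid | CC(C)=C(C)CC(=O)O | intermediate
31 | O-(3,4-dimethylpent-3-enoyl)-N,N'-dicyclohexylisourea | CC(C)=C(C)CC(=O)OC(=NC1CCCCC1)NC1CCCCC1 | intermediate
32 | (1R)-1-(5,8-dihydroxy-1,4-dioxo-1,4-dihydronaphthalen-2-yl)-4-methylpent-3-en-1-yl 3,4-dimethylpent-3-enoate | CC(C)=CC[C@@H](OC(=O)CC(C)=C(C)C)C1=CC(=O)c2c(O)ccc(O)c2C1=O | target

Total step count: 15. Longest linear sequence: 9 steps (1, 2, 3, 4, 5, 10, 11, 12, 15).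

Steps most likely to fail

1. Step 11 (key step).
- What may go wrong: the dearomatising ring opening may need a temperature at which the electron-rich naphthalenediol loses silanol from its benzylic position. The ketene may also be intercepted before it cyclises.
- Fallback: it sets out from 9 and 12 and comes back at 23. The same C1–C2 bond is closed on a metal instead of thermally.
- Amide 12 and ethynylmagnesium bromide should give 6-methylhept-5-en-1-yn-3-one F1.
- Midland reduction with B-isopinocampheyl-9-borabicyclo[3.3.1]nonane derived from (+)-α-pinene should give (R)-6-methylhept-5-en-1-yn-3-ol F2.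
- TBSCl and imidazole should then give (R)-3-(tert-butyldimethylsilyloxy)-6-methylhept-5-en-1-yne F3.
- CoCl(PPh3)3 inserts into the C7–C8 bond of dione 9 to give the chlorobis(triphenylphosphine)phthaloylcobalt complex F4.
- With AgBF4 in MeCN at 80 °C, F4 takes up alkyne F3. Alkyne insertion at the unsubstituted carbon, followed by reductive elimination between the second acyl carbon and the substituted vinyl carbon, closes the ring and releases 23 directly at the quinone level. The symmetry of the phthaloyl unit again removes any regiochemical question.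

2. Step 10.
- What may go wrong: a second addition to the remaining carbonyl, cleavage of the four-membered ring by the lithium alkoxide before the quench, or migration of an aryl silyl group to the new alkoxide.
- Fallback: it sets out from 9 and comes back at 19. One carbonyl is masked first.
- MeOSiMe3 with catalytic Me3SiOSO2CF3 in CH2Cl2 at −78 °C should convert 9 into 8,8-dimethoxy-2,5-bis(tert-butyldimethylsilyloxy)bicyclo[4.2.0]octa-1,3,5-trien-7-one F5.
- Vinyllithium 18 then finds a single carbonyl, and the resulting alkoxide has no acyl neighbour to expel. This should give the ketal carbinol 7-[(1E,3R)-3-(tert-butyldimethylsilyloxy)-6-methylhepta-1,5-dien-1-yl]-8,8-dimethoxy-2,5-bis(tert-butyldimethylsilyloxy)bicyclo[4.2.0]octa-1,3,5-trien-7-ol F6.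
- Brief treatment with dilute aqueous acid, as in the second stage of step 1, unmasks the ketone and gives 19.

3. Step 2.
- What may go wrong: electrophilic bromination of the electron-rich dimethoxyarene ring in competition with radical substitution at the methylene group.
- Fallback: it sets out from 5 and comes back at 8, so steps 3 and 4 are bypassed. The ring is made electron-poor before the bromination.
- BBr3 should convert 5 into 2,5-dihydroxybicyclo[4.2.0]octa-1,3,5-trien-7-one F7.
- Ac2O in pyridine should give 7-oxobicyclo[4.2.0]octa-1,3,5-triene-2,5-diyl diacetate F8.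
- NBS under the radical conditions of step 2 should give 8,8-dibromo-7-oxobicyclo[4.2.0]octa-1,3,5-triene-2,5-diyl diacetate F9.
- Hot aqueous H2SO4 hydrolyses the geminal dibromide and both acetates in one operation to give 8.

Further compounds
F1 | step 11 | 6-methylhept-5-en-1-yn-3-one | C#CC(=O)CC=C(C)C
F2 | step 11 | (R)-6-methylhept-5-en-1-yn-3-ol | CC(C)=CC[C@@H](O)C#C
F3 | step 11 | (R)-3-(tert-butyldimethylsilyloxy)-6-methylhept-5-en-1-yne | CC(C)=CC[C@@H](O[Si](C)(C)C(C)(C)C)C#C
F4 | step 11 | chlorobis(triphenylphosphine)[3,6-bis(tert-butyldimethylsilyloxy)phthaloyl]cobalt | CC(C)(C)[Si](C)(C)Oc1ccc(O[Si](C)(C)C(C)(C)C)c2c1C(=O)[Co-2](Cl)([P+](c1ccccc1)(c1ccccc1)c1ccccc1)([P+](c1ccccc1)(c1ccccc1)c1ccccc1)C2=O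
F5 | step 10 | 8,8-dimethoxy-2,5-bis(tert-butyldimethylsilyloxy)bicyclo[4.2.0]octa-1,3,5-trien-7-one | COC1(OC)C(=O)c2c(O[Si](C)(C)C(C)(C)C)ccc(O[Si](C)(C)C(C)(C)C)c21
F6 | step 10 | 7-[(1E,3R)-3-(tert-butyldimethylsilyloxy)-6-methylhepta-1,5-dien-1-yl]-8,8-dimethoxy-2,5-bis(tert-butyldimethylsilyloxy)bicyclo[4.2.0]octa-1,3,5-trien-7-ol | CC(C)=CC[C@@H](O[Si](C)(C)C(C)(C)C)/C=C/C1(O)c2c(O[Si](C)(C)C(C)(C)C)ccc(O[Si](C)(C)C(C)(C)C)c2C1(OC)OC
F7 | step 2 | 2,5-dihydroxybicyclo[4.2.0]octa-1,3,5-trien-7-one | Oc1ccc(O)c2c1CC2=O
F8 | step 2 | 7-oxobicyclo[4.2.0]octa-1,3,5-triene-2,5-diyl diacetate | CC(=O)Oc1ccc(OC(C)=O)c2c1CC2=O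
F9 | step 2 | 8,8-dibromo-7-oxobicyclo[4.2.0]octa-1,3,5-triene-2,5-diyl diacetate | CC(=O)Oc1ccc(OC(C)=O)c2c1C(Br)(Br)C2=O
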